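**Retrosynthetic overview**
1. The route rests on the enol-lactone double bond C3=C4 of isochromenone ring B, which sits between C4a of ring A and the butadienyl chain. C4 and C3 are read as the two carbons of a terminal alkyne and O2 as a carboxylate oxygen, so ring B is opened to an o-iodobenzoic acid and a dienyne (bonds C4–C4a and O2–C3).
2. The ring A partner, 3-chloro-2-iodo-4,6-bis(methoxymethoxy)benzoic acid, comes from 1-iodo-3,5-dimethoxybenzene by formylation, chlorination, exchange of methyl for MOM ethers and aldehyde oxidation.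
3. The dienyne comes from 2-deoxy-D-ribose, whose C3 and C4 become oxolane C3 and C2. The C5 methyl centre is set by MeLi addition to the lactone and silane reduction of the hemiketal; the chain is grown by vinylogous olefination, redox adjustment and alkyne homologation.
4. Ring order: the oxolane first (from the sugar), ring A carried in from the arene, ring B closed in the coupling step; one acidic deprotection ends the route.

Key step: step 16

Remark: the core is numbered as 1H-isochromen-1-one (C1 carbonyl, O2, C3, C4, C4a to C8a) and the side ring as oxolane (O1, C2 to C5); the sugar is assumed to deliver oxolane C2 and C3 unchanged, so only C5 has to be created.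

**Route**

Step 1
Reactants: 1 1-iodo-3,5-dimethoxybenzene
Product: 3 2-iodo-4,6-dimethoxybenzaldehyde, via aryl iminium chloride 2 (not isolated)
Conditions: POCl3, DMF, 0 → 70 °C; then H2O, 0 °C → rt
Reagents that add atoms: N,N-dimethylformamide CN(C)C=O; water O
Why: Vilsmeier–Haack formylation, in which the chloroiminium ion attacks the ring carbon ortho to iodine, para to one methoxy group and ortho to the other (the usual site in 5-halo-1,3-dimethoxybenzenes), and water then hydrolyses iminium salt 2 to the aldehyde.

Step 2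
Reactants: 3 2-iodo-4,6-dimethoxybenzaldehyde
Product: 4 3-chloro-2-iodo-4,6-dimethoxybenzaldehyde
Conditions: NCS, DMF, rt → 40 °C
Reagents that add atoms: N-chlorosuccinimide O=C1CCC(=O)N1Cl
Why: Electrophilic aromatic chlorination that should go to C3, which is para to the C6 methoxy and ortho to the C4 methoxy group (the same kind of site that was formylated in step 1) rather than to C5 between the two ethers, while NCS leaves the aryl iodide and the aldehyde untouched.

Step 3
Reactants: 4 3-chloro-2-iodo-4,6-dimethoxybenzaldehyde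
Product: 5 3-chloro-4,6-dihydroxy-2-iodobenzaldehyde
Conditions: BBr3, CH2Cl2, −78 °C → rt; then H2O
Reagents that add atoms: none
Why: Lewis-acid cleavage of aryl methyl ethers, in which BBr3 complexes each ether oxygen and bromide removes the methyl group by SN2 (the ortho ether helped by chelation to the aldehyde), with the aryl halides inert.

Step 4
Reactants: 5 3-chloro-4,6-dihydroxy-2-iodobenzaldehyde
Product: 6 3-chloro-2-iodo-4,6-bis(methoxymethoxy)benzaldehyde
Conditions: NaH, MOMCl, DMF, 0 °C → rt
Reagents that add atoms: chloromethyl methyl ether COCCl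
Why: Williamson-type O-alkylation of both sodium phenoxides, NaH being strong enough to break the hydrogen bond of the ortho hydroxyl to the aldehyde so that both phenols are masked as acetals that tolerate the basic coupling later.

Step 5
Reactants: 6 3-chloro-2-iodo-4,6-bis(methoxymethoxy)benzaldehyde
Product: 7 3-chloro-2-iodo-4,6-bis(methoxymethoxy)benzoic acid
Conditions: NaClO2, NaH2PO4, 2-methyl-2-butene, t-BuOH/H2O, rt
Reagents that add atoms: sodium chlorite [Na+].[O-]Cl=O
Why: Pinnick oxidation, in which chlorous acid adds to the hindered aldehyde and fragments to the acid at about pH 4, where the aryl MOM ethers and the C–I bond survive and 2-methyl-2-butene traps the HOCl formed.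

Step 6
Reactants: 8 2-deoxy-D-ribose
Product: 9 2-deoxy-D-ribono-1,4-lactone
Conditions: Br2, H2O, rt, dark
Reagents that add atoms: none
Why: Bromine-water oxidation of an aldose, in which the cyclic hemiacetal is oxidised at C1 and the aldonic acid settles as the five-membered 1,4-lactone, with C3 and C4 of the sugar untouched.

Step 7
Reactants: 9 2-deoxy-D-ribono-1,4-lactone
Product: 10 (4S,5R)-4-(tert-butyldimethylsilyloxy)-5-[(tert-butyldimethylsilyloxy)methyl]oxolan-2-one
Conditions: TBSCl, imidazole, DMF, rt
Reagents that add atoms: tert-butyldimethylsilyl chloride CC(C)(C)[Si](C)(C)Cl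
Why: Imidazole-promoted silyl ether formation on the primary and the secondary hydroxyl, which removes both acidic protons before the organolithium step.

Step 8
Reactants: 10 bis-silylated lactone
Product: 11 (4S,5R)-4-(tert-butyldimethylsilyloxy)-5-[(tert-butyldimethylsilyloxy)methyl]-2-methyloxolan-2-ol (both C2 epimers)
Conditions: MeLi, THF, −78 °C; then aq. NH4Cl
Reagents that add atoms: methyllithium [Li]C
Why: Mono-addition of an organolithium to a lactone carbonyl, in which the tetrahedral lithium alkoxide persists at −78 °C until the quench so that no second addition occurs; the C2 mixture is irrelevant because this carbon becomes planar in step 9.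

Step 9
Reactants: 11 methyl hemiketal
Product: 12 tert-butyl{[(2R,3S,5S)-3-(tert-butyldimethylsilyloxy)-5-methyloxolan-2-yl]methoxy}dimethylsilane
Conditions: Et3SiH, BF3·OEt2, CH2Cl2, −78 → −40 °C
Reagents that add atoms: none
Why: Ionic hydrogenation of a hemiketal, in which the oxocarbenium ion at the methyl-bearing carbon takes hydride on the face cis to the C3 silyloxy group (inside attack on the envelope with the 3-alkoxy group pseudoaxial, as in β-selective reductions of 2-deoxyribofuranosyl hemiketals), so the methyl group ends cis to the C2 silyloxymethyl arm and C5 is set as S.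

Step 10
Reactants: 12 bis-silyl ether
Product: 13 [(2R,3S,5S)-3-(tert-butyldimethylsilyloxy)-5-methyloxolan-2-yl]methanol
Conditions: CSA (cat.), MeOH/CH2Cl2, 0 °C
Reagents that add atoms: none
Why: Acid-catalysed methanolysis of a silyl ether, selective because the primary TBS ether is far less hindered than the secondary one on the ring.

Step 11
Reactants: 13 primary alcohol
Product: 14 (2S,3S,5S)-3-(tert-butyldimethylsilyloxy)-5-methyloxolane-2-carbaldehyde
Conditions: Dess–Martin periodinane, CH2Cl2, 0 °C → rt
Reagents that add atoms: none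
Why: Dess–Martin oxidation under near-neutral conditions, chosen so that the α-alkoxy aldehyde is not epimerised at C2 and the β-silyloxy group is not eliminated; the crude aldehyde is used at once.

Step 12
Reactants: 14 aldehyde; 15 triethyl 4-phosphonocrotonate
Product: 16 ethyl (2E,4E)-5-[(2R,3S,5S)-3-(tert-butyldimethylsilyloxy)-5-methyloxolan-2-yl]penta-2,4-dienoate
Conditions: LiN(SiMe3)2, THF, −78 → 0 °C
Reagents that add atoms: triethyl 4-phosphonocrotonate CCOC(=O)/C=C/CP(=O)(OCC)OCC
Why: Vinylogous Horner–Wadsworth–Emmons olefination, in which the lithiated phosphonate adds through the carbon next to phosphorus and syn-elimination of phosphate from the equilibrated adduct gives the new double bond E while the crotonate double bond keeps its E geometry.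

Step 13
Reactants: 16 dienoate
Product: 17 (2E,4E)-5-[(2R,3S,5S)-3-(tert-butyldimethylsilyloxy)-5-methyloxolan-2-yl]penta-2,4-dien-1-ol
Conditions: i-Bu2AlH, CH2Cl2, −78 °C; then aq. KNaC4H4O6
Reagents that add atoms: none
Why: 1,2-Reduction of a conjugated ester by i-Bu2AlH to the dienyl alcohol at low temperature, with the silyl ether and the diene left alone.

Step 14
Reactants: 17 dienol
Product: 18 (2E,4E)-5-[(2R,3S,5S)-3-(tert-butyldimethylsilyloxy)-5-methyloxolan-2-yl]penta-2,4-dienal
Conditions: MnO2, CH2Cl2, rt
Reagents that add atoms: none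
Why: Chemoselective MnO2 oxidation of an allylic alcohol to the conjugated aldehyde under neutral heterogeneous conditions that should neither touch the silyl ether nor scramble the E,E geometry.

Step 15
Reactants: 18 dienal; 19 dimethyl (1-diazo-2-oxopropyl)phosphonate
Product: 20 tert-butyl{[(2R,3S,5S)-2-[(1E,3E)-hexa-1,3-dien-5-yn-1-yl]-5-methyloxolan-3-yl]oxy}dimethylsilane
Conditions: K2CO3, MeOH, 0 °C → rt
Reagents that add atoms: dimethyl (1-diazo-2-oxopropyl)phosphonate COP(=O)(OC)C(=[N+]=[N-])C(C)=O
Why: Ohira–Bestmann homologation, in which methoxide deacylates 19 to the diazomethylphosphonate anion, this adds to the aldehyde and loses dimethyl phosphate and N2, and the alkylidene carbene rearranges by 1,2-hydrogen shift to the terminal alkyne under base mild enough for the TBS ether.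

Step 16
Reactants: 7 3-chloro-2-iodo-4,6-bis(methoxymethoxy)benzoic acid; 20 dienyne
Product: 22 3-[(1E,3E)-4-[(2R,3S,5S)-3-(tert-butyldimethylsilyloxy)-5-methyloxolan-2-yl]buta-1,3-dien-1-yl]-5-chloro-6,8-bis(methoxymethoxy)-1H-isochromen-1-one, via alkynylbenzoic acid 21 (not isolated)
Conditions: Pd(PPh3)4 (5 mol %), ZnCl2, Et3N, degassed DMF, 80 °C
Reagents that add atoms: none
Why: Pd(PPh3)4 supplies zerovalent palladium, which enters the C–I bond of 7 much faster than the C–Cl bond; the alkynylzinc species formed from 20 with ZnCl2 and Et3N transmetalates, and reductive elimination forges C4–C4a to give the 2-alkynylbenzoic acid 21 (a copper-free Sonogashira-type coupling). ZnCl2 then acts as a π-acid on the triple bond and the carboxylate oxygen adds anti to the alkyne carbon remote from ring A, a 6-endo-dig closure that forms O2–C3 and pyranone ring B, and protonation at C4 releases 22. The closest known reaction is the heteroannulation of 2-iodobenzoic acids with terminal alkynes to 3-substituted isocoumarins mediated by Pd(PPh3)4 and ZnCl2. No stereocentre is created, and the E,E-diene and the three oxolane centres are spectators. The selectivity needed is 6-endo over 5-exo closure (ylidenephthalide); the absence of copper, the Lewis acid, and the dienyl group that stabilises developing positive charge at C3 should all steer oxygen to C3. The silyl and MOM ethers should tolerate the amine-buffered medium.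

Step 17
Reactants: 22 protected isocoumarin
Product: 23 5-chloro-6,8-dihydroxy-3-[(1E,3E)-4-[(2R,3S,5S)-3-hydroxy-5-methyloxolan-2-yl]buta-1,3-dien-1-yl]-1H-isochromen-1-one (CNP0086741.1)
Conditions: 3 M aq. HCl, MeOH, rt → 40 °C
Reagents that add atoms: none
Why: Acid-catalysed acetal exchange and silyl ether solvolysis in methanol should remove both MOM groups and the TBS group in one operation, the isocoumarin enol lactone and the oxolane being stable to dilute acid at this temperature and no stereocentre being touched.

**Compound list**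
1 | 1-iodo-3,5-dimethoxybenzene | COc1cc(I)cc(OC)c1 | starting material
2 | [(2-iodo-4,6-dimethoxyphenyl)methylidene]dimethylammonium chloride | C[N+](C)=Cc1c(I)cc(OC)cc1OC.[Cl-] | intermediate
3 | 2-iodo-4,6-dimethoxybenzaldehyde | O=Cc1c(I)cc(OC)cc1OC | intermediate
4 | 3-chloro-2-iodo-4,6-dimethoxybenzaldehyde | O=Cc1c(I)c(Cl)c(OC)cc1OC | intermediate
5 | 3-chloro-4,6-dihydroxy-2-iodobenzaldehyde | O=Cc1c(I)c(Cl)c(O)cc1O | intermediate
6 | 3-chloro-2-iodo-4,6-bis(methoxymethoxy)benzaldehyde | O=Cc1c(I)c(Cl)c(OCOC)cc1OCOC | intermediate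
7 | 3-chloro-2-iodo-4,6-bis(methoxymethoxy)benzoic acid | OC(=O)c1c(I)c(Cl)c(OCOC)cc1OCOC | intermediate
8 | 2-deoxy-D-ribose | O=CC[C@H](O)[C@H](O)CO | starting material
9 | 2-deoxy-D-ribono-1,4-lactone, (4S,5R)-4-hydroxy-5-(hydroxymethyl)oxolan-2-one | O=C1C[C@H](O)[C@@H](CO)O1 | intermediate
10 | (4S,5R)-4-(tert-butyldimethylsilyloxy)-5-[(tert-butyldimethylsilyloxy)methyl]oxolan-2-one | O=C1C[C@H](O[Si](C)(C)C(C)(C)C)[C@@H](CO[Si](C)(C)C(C)(C)C)O1 | intermediate
11 | (4S,5R)-4-(tert-butyldimethylsilyloxy)-5-[(tert-butyldimethylsilyloxy)methyl]-2-methyloxolan-2-ol, both C2 epimers | CC1(O)C[C@H](O[Si](C)(C)C(C)(C)C)[C@@H](CO[Si](C)(C)C(C)(C)C)O1 | intermediate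
12 | tert-butyl{[(2R,3S,5S)-3-(tert-butyldimethylsilyloxy)-5-methyloxolan-2-yl]methoxy}dimethylsilane | C[C@H]1C[C@H](O[Si](C)(C)C(C)(C)C)[C@@H](CO[Si](C)(C)C(C)(C)C)O1 | intermediate
13 | [(2R,3S,5S)-3-(tert-butyldimethylsilyloxy)-5-methyloxolan-2-yl]methanol | C[C@H]1C[C@H](O[Si](C)(C)C(C)(C)C)[C@@H](CO)O1 | intermediate
14 | (2S,3S,5S)-3-(tert-butyldimethylsilyloxy)-5-methyloxolane-2-carbaldehyde | C[C@H]1C[C@H](O[Si](C)(C)C(C)(C)C)[C@@H](C=O)O1 | intermediate
15 | triethyl 4-phosphonocrotonate | CCOC(=O)/C=C/CP(=O)(OCC)OCC | starting material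
16 | ethyl (2E,4E)-5-[(2R,3S,5S)-3-(tert-butyldimethylsilyloxy)-5-methyloxolan-2-yl]penta-2,4-dienoate | C[C@H]1C[C@H](O[Si](C)(C)C(C)(C)C)[C@@H](/C=C/C=C/C(=O)OCC)O1 | intermediate
17 | (2E,4E)-5-[(2R,3S,5S)-3-(tert-butyldimethylsilyloxy)-5-methyloxolan-2-yl]penta-2,4-dien-1-ol | C[C@H]1C[C@H](O[Si](C)(C)C(C)(C)C)[C@@H](/C=C/C=C/CO)O1 | intermediate
18 | (2E,4E)-5-[(2R,3S,5S)-3-(tert-butyldimethylsilyloxy)-5-methyloxolan-2-yl]penta-2,4-dienal | C[C@H]1C[C@H](O[Si](C)(C)C(C)(C)C)[C@@H](/C=C/C=C/C=O)O1 | intermediate
19 | dimethyl (1-diazo-2-oxopropyl)phosphonate | COP(=O)(OC)C(=[N+]=[N-])C(C)=O | starting material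
20 | tert-butyl{[(2R,3S,5S)-2-[(1E,3E)-hexa-1,3-dien-5-yn-1-yl]-5-methyloxolan-3-yl]oxy}dimethylsilane | C[C@H]1C[C@H](O[Si](C)(C)C(C)(C)C)[C@@H](/C=C/C=C/C#C)O1 | intermediate
21 | 3-chloro-4,6-bis(methoxymethoxy)-2-[(3E,5E)-6-[(2R,3S,5S)-3-(tert-butyldimethylsilyloxy)-5-methyloxolan-2-yl]hexa-3,5-dien-1-yn-1-yl]benzoic acid | C[C@H]1C[C@H](O[Si](C)(C)C(C)(C)C)[C@@H](/C=C/C=C/C#Cc2c(Cl)c(OCOC)cc(OCOC)c2C(=O)O)O1 | intermediate
22 | 3-[(1E,3E)-4-[(2R,3S,5S)-3-(tert-butyldimethylsilyloxy)-5-methyloxolan-2-yl]buta-1,3-dien-1-yl]-5-chloro-6,8-bis(methoxymethoxy)-1H-isochromen-1-one | C[C@H]1C[C@H](O[Si](C)(C)C(C)(C)C)[C@@H](/C=C/C=C/c2cc3c(Cl)c(OCOC)cc(OCOC)c3c(=O)o2)O1 | intermediate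
23 | 5-chloro-6,8-dihydroxy-3-[(1E,3E)-4-[(2R,3S,5S)-3-hydroxy-5-methyloxolan-2-yl]buta-1,3-dien-1-yl]-1H-isochromen-1-one | C[C@H]1C[C@H](O)[C@@H](/C=C/C=C/c2cc3c(Cl)c(O)cc(O)c3c(=O)o2)O1 | target

**Step count**
Total: 17 steps. Longest linear sequence: 12 steps (steps 6 to 17, from 2-deoxy-D-ribose); the arene branch (steps 1 to 5) joins at step 16.

**Steps most likely to fail, with fallbacks**

Step 16. The carboxylate may close in the 5-exo mode to the ylidenephthalide. The hindered acid may lose iodine or CO2 before coupling. The dienyne may dimerise or isomerise at 80 °C. The fallback separates bond formation from ring closure and sets out from aldehyde 6 and dienyne 20. A Sonogashira coupling (PdCl2(PPh3)2, CuI, Et3N, THF, rt), in which no carboxylate is present to cyclise, should give 3-chloro-4,6-bis(methoxymethoxy)-2-[(3E,5E)-6-[(2R,3S,5S)-3-(tert-butyldimethylsilyloxy)-5-methyloxolan-2-yl]hexa-3,5-dien-1-yn-1-yl]benzaldehyde F1. Pinnick oxidation (NaClO2, NaH2PO4, 2-methyl-2-butene, t-BuOH/H2O) then gives acid 21, now isolated. Ring B is closed in a separate 6-endo cycloisomerisation with PdCl2(MeCN)2 (divalent palladium as π-acid) and Et3N in THF, which comes back to the route at 22.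

Step 15. Methoxide may add in conjugate fashion to the dienal or to the diazoalkene intermediate. The base may erode the E,E geometry, and conversion may stall. The fallback avoids methanol and carbonate and sets out from dienal 18. Dibromo-olefination (CBr4, PPh3, Et3N, CH2Cl2, 0 °C) should give tert-butyl{[(2R,3S,5S)-2-[(1E,3E)-6,6-dibromohexa-1,3,5-trien-1-yl]-5-methyloxolan-3-yl]oxy}dimethylsilane F2. Treatment with n-BuLi (THF, −78 °C, then aq. NH4Cl) brings about bromine–lithium exchange and Fritsch–Buttenberg–Wiechell rearrangement (Corey–Fuchs sequence) and comes back to the route at 20.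

Step 12. The lithiated phosphonate may enolise the α-alkoxy aldehyde, with epimerisation at C2 or β-elimination of the C3 silyloxy group. The new double bond may also form with incomplete E selectivity. The fallback builds the diene two carbons at a time without strong base and sets out from aldehyde 14. A Wittig reaction with the neutral stabilised ylide Ph3P=CHCHO (toluene, rt → 50 °C) should give (2E)-3-[(2R,3S,5S)-3-(tert-butyldimethylsilyloxy)-5-methyloxolan-2-yl]prop-2-enal F3. A Horner–Wadsworth–Emmons reaction with triethyl phosphonoacetate under LiCl/DBU in MeCN then comes back to the route at 16.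

**Further compounds**
F1 | step 16 | 3-chloro-4,6-bis(methoxymethoxy)-2-[(3E,5E)-6-[(2R,3S,5S)-3-(tert-butyldimethylsilyloxy)-5-methyloxolan-2-yl]hexa-3,5-dien-1-yn-1-yl]benzaldehyde | C[C@H]1C[C@H](O[Si](C)(C)C(C)(C)C)[C@@H](/C=C/C=C/C#Cc2c(Cl)c(OCOC)cc(OCOC)c2C=O)O1
F2 | step 15 | tert-butyl{[(2R,3S,5S)-2-[(1E,3E)-6,6-dibromohexa-1,3,5-trien-1-yl]-5-methyloxolan-3-yl]oxy}dimethylsilane | C[C@H]1C[C@H](O[Si](C)(C)C(C)(C)C)[C@@H](/C=C/C=C/C=C(Br)Br)O1
F3 | step 12 | (2E)-3-[(2R,3S,5S)-3-(tert-butyldimethylsilyloxy)-5-methyloxolan-2-yl]prop-2-enal | C[C@H]1C[C@H](O[Si](C)(C)C(C)(C)C)[C@@H](/C=C/C=O)O1
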